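**Retrosynthetic overview**

1. Target 17 comes from 14 by O5'-methylation, O2'-desilylation and debenzylation; nothing skeletal changes after the key step.
2. The strategy rests on ring B (C1'–C6') being a hydroquinone core: the oxygens at C2' and C5' are para, with ArO at C4', CO2H at C1' beside the C2' OH, and heptyl at C6' beside the C5' OMe. Ring B is cut at C1'–C2' and C5'–C6' into 4-aryloxy-2-silyloxyfuran 9 (C2'–C5' with both oxygens) and benzyl dec-2-ynoate 12 (C1', C6', ester, heptyl).
3. Furan 9 comes from butenolide 8, which comes from ring A phenol 6 and 4-bromofuran-2(5H)-one 7; the diaryl ether C4'–O bond is therefore made before ring B exists.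
4. Phenol 6 comes from 5-heptylresorcinol 1 by formylation, 4-O-methylation, oxidation and benzylation; ynoate 12 comes from 1-nonyne 10.
5. Ring order: ring A is bought, the furan is a temporary ring, and ring B is the only ring built (step 8).

Key step: step 8

Remark: the target has no stereocentre and no configurationally stable axis, so the route has no stereochemistry to set. Ring B locants (C1' = carboxyl carbon) are used throughout.

**Route**

Step 1
Reactants: 1 5-heptylresorcinol
Product: 3 6-heptyl-2,4-dihydroxybenzaldehyde, via aryl iminium chloride 2 (not isolated)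
Conditions: POCl3, DMF, 0 °C to rt; then H2O, 50 °C
Reagents that add atoms: N,N-dimethylformamide CN(C)C=O; water O
Why: Vilsmeier–Haack formylation of a 5-alkylresorcinol goes to C4 (para to one OH, ortho to the other) and not to the doubly flanked C2, so the ring A carbon substituent is placed more dependably than by a Kolbe–Schmitt carboxylation.

Step 2
Reactants: 3 6-heptyl-2,4-dihydroxybenzaldehyde
Product: 4 2-heptyl-6-hydroxy-4-methoxybenzaldehyde
Conditions: MeI (1.05 equiv), K2CO3 (1.1 equiv), acetone, rt
Reagents that add atoms: iodomethane CI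
Why: Williamson methylation should take only the para hydroxyl, because the ortho hydroxyl is held in a hydrogen bond to the formyl group and is much less nucleophilic.

Step 3
Reactants: 4 2-heptyl-6-hydroxy-4-methoxybenzaldehyde
Product: 5 2-heptyl-6-hydroxy-4-methoxybenzoic acid
Conditions: NaClO2, NaH2PO4, 2-methyl-2-butene, t-BuOH/THF/H2O, 0 °C to rt
Reagents that add atoms: sodium chlorite [Na+].[O-]Cl=O
Why: Pinnick oxidation converts the aryl aldehyde to the acid under buffered conditions, and the alkene scavenger removes HOCl before it can chlorinate the electron-rich ring.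

Step 4
Reactants: 5 2-heptyl-6-hydroxy-4-methoxybenzoic acid
Product: 6 benzyl 2-heptyl-6-hydroxy-4-methoxybenzoate
Conditions: BnBr, KHCO3, DMF, rt
Reagents that add atoms: benzyl bromide BrCc1ccccc1
Why: Hydrogencarbonate ionises the carboxylic acid but not the chelated phenol, so SN2 alkylation with benzyl bromide should give the ester with the phenol left free.

Step 5
Reactants: 6 benzyl 2-heptyl-6-hydroxy-4-methoxybenzoate; 7 4-bromofuran-2(5H)-one
Product: 8 benzyl 2-heptyl-4-methoxy-6-[(5-oxo-2,5-dihydrofuran-3-yl)oxy]benzoate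
Conditions: K2CO3, MeCN, rt to 40 °C
Reagents that add atoms: none
Why: The β-bromobutenolide is a vinylogous acyl bromide, so the phenoxide should add at C4 and expel bromide (conjugate addition–elimination) to give the 4-aryloxybutenolide.

Step 6
Reactants: 8 benzyl 2-heptyl-4-methoxy-6-[(5-oxo-2,5-dihydrofuran-3-yl)oxy]benzoate
Product: 9 benzyl 2-heptyl-4-methoxy-6-[(5-tert-butyldimethylsilyloxyfuran-3-yl)oxy]benzoate
Conditions: TBSOTf, Et3N, CH2Cl2, 0 °C; pentane extraction, no aqueous work-up
Reagents that add atoms: tert-butyldimethylsilyl trifluoromethanesulfonate CC(C)(C)[Si](C)(C)OS(=O)(=O)C(F)(F)F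
Why: Soft enolisation (O-silylation of the lactone carbonyl, then loss of a γ-proton from C5 to triethylamine) gives the aromatic 2-silyloxyfuran, and the molecule has no other enolisable site.

Step 7
Reactants: 10 1-nonyne
Product: 12 benzyl dec-2-ynoate, via lithium nonynide 11 (not isolated)
Conditions: n-BuLi, THF, −78 °C; then BnOCOCl, −78 to 0 °C
Reagents that add atoms: benzyl chloroformate O=C(Cl)OCc1ccccc1
Why: C-acylation of a lithium acetylide with a chloroformate at low temperature is the standard one-step route to a 2-alkynoate.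

Step 8
Reactants: 9 benzyl 2-heptyl-4-methoxy-6-[(5-tert-butyldimethylsilyloxyfuran-3-yl)oxy]benzoate; 12 benzyl dec-2-ynoate
Product: 14 benzyl 2-[4-(benzyloxycarbonyl)-5-(tert-butyldimethylsilyloxy)-3-heptyl-2-hydroxyphenoxy]-6-heptyl-4-methoxybenzoate, via 7-oxanorbornadiene cycloadduct 13 (not isolated)
Conditions: 12 (2 equiv), PhMe (1 M), 90 °C, sealed tube, Ar
Reagents that add atoms: none
Why: The furan of 9 is a cyclic 1,3-dioxygenated diene (OSi on C2, OAr on C4), so it should add the ynoate in a normal-demand, asynchronous [4+2] in which the C5–C6' bond leads and the C2–C1' bond follows, giving oxanorbornadiene 13. In 13 the bridge C–O bond at the silyl ketal carbon ionises to an oxocarbenium ion that is also stabilised vinylogously by the aryloxy group, and loss of the proton on the other bridgehead aromatises the ring, leaving the former furan oxygen as the C5' hydroxyl and the silyl group on O2'. The closest known reaction type is the Diels–Alder reaction of 2-silyloxy- and 2-alkoxyfurans with acetylenic esters, which gives 4-oxygenated phenols by the same bridge opening. Ring B is closed by an intermolecular [4+2] cycloaddition that forms both new C–C bonds (C1'–C2' and C5'–C6'); the two bridgehead stereocentres of 13 are erased on aromatisation, so no stereocentre has to be controlled. The step needs regioselectivity, which is secured because furan C5 is the unsubstituted, nucleophilic terminus (activated by both the 2-silyloxy and 4-aryloxy groups, as in a Danishefsky-type diene) and pairs with the electrophilic, heptyl-bearing β-carbon of the ynoate, while the direction of bridge opening is fixed by the ketal carbon. The aryloxy-bearing carbon stays sp2 throughout, so the diaryl ether is not at risk.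

Step 9
Reactants: 14 benzyl 2-[4-(benzyloxycarbonyl)-5-(tert-butyldimethylsilyloxy)-3-heptyl-2-hydroxyphenoxy]-6-heptyl-4-methoxybenzoate
Product: 15 benzyl 2-[4-(benzyloxycarbonyl)-5-(tert-butyldimethylsilyloxy)-3-heptyl-2-methoxyphenoxy]-6-heptyl-4-methoxybenzoate
Conditions: MeI, K2CO3, acetone, rt
Reagents that add atoms: iodomethane CI
Why: Williamson methylation should take the only free phenol (C5'), since O2' is silylated and, even if unmasked, would be deactivated by hydrogen bonding to the adjacent ester.

Step 10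
Reactants: 15 benzyl 2-[4-(benzyloxycarbonyl)-5-(tert-butyldimethylsilyloxy)-3-heptyl-2-methoxyphenoxy]-6-heptyl-4-methoxybenzoate
Product: 16 benzyl 2-[4-(benzyloxycarbonyl)-3-heptyl-5-hydroxy-2-methoxyphenoxy]-6-heptyl-4-methoxybenzoate
Conditions: TBAF, AcOH, THF, 0 °C
Reagents that add atoms: none
Why: Fluoride cleaves the aryl silyl ether rapidly, and the acetic acid buffer protonates the phenoxide so that the benzyl esters are not attacked.

Step 11
Reactants: 16 benzyl 2-[4-(benzyloxycarbonyl)-3-heptyl-5-hydroxy-2-methoxyphenoxy]-6-heptyl-4-methoxybenzoate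
Product: 17 2-(4-carboxy-3-heptyl-5-hydroxy-2-methoxyphenoxy)-6-heptyl-4-methoxybenzoic acid (target)
Conditions: H2 (1 atm), 10% Pd/C, EtOAc, rt
Reagents that add atoms: none
Why: Catalytic hydrogenolysis removes both benzyl esters at room temperature, while the diaryl ether, the aryl methyl ethers and the arenes are inert and the salicylic-type acids are not heated.

**Compound list**

1 | 5-heptylresorcinol (5-heptylbenzene-1,3-diol) | CCCCCCCc1cc(O)cc(O)c1 | starting material
2 | [(2-heptyl-4,6-dihydroxyphenyl)methylidene]dimethylammonium chloride | CCCCCCCc1cc(O)cc(O)c1C=[N+](C)C.[Cl-] | intermediate (not isolated)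
3 | 6-heptyl-2,4-dihydroxybenzaldehyde | CCCCCCCc1cc(O)cc(O)c1C=O | intermediate
4 | 2-heptyl-6-hydroxy-4-methoxybenzaldehyde | CCCCCCCc1cc(OC)cc(O)c1C=O | intermediate
5 | 2-heptyl-6-hydroxy-4-methoxybenzoic acid | CCCCCCCc1cc(OC)cc(O)c1C(=O)O | intermediate
6 | benzyl 2-heptyl-6-hydroxy-4-methoxybenzoate | CCCCCCCc1cc(OC)cc(O)c1C(=O)OCc1ccccc1 | intermediate
7 | 4-bromofuran-2(5H)-one | O=C1C=C(Br)CO1 | starting material
8 | benzyl 2-heptyl-4-methoxy-6-[(5-oxo-2,5-dihydrofuran-3-yl)oxy]benzoate | CCCCCCCc1cc(OC)cc(OC2=CC(=O)OC2)c1C(=O)OCc1ccccc1 | intermediate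
9 | benzyl 2-heptyl-4-methoxy-6-[(5-tert-butyldimethylsilyloxyfuran-3-yl)oxy]benzoate | CCCCCCCc1cc(OC)cc(Oc2coc(O[Si](C)(C)C(C)(C)C)c2)c1C(=O)OCc1ccccc1 | intermediate (key-step precursor)
10 | 1-nonyne | CCCCCCCC#C | starting material
11 | lithium non-1-yn-1-ide | CCCCCCCC#C[Li] | intermediate (not isolated)
12 | benzyl dec-2-ynoate | CCCCCCCC#CC(=O)OCc1ccccc1 | intermediate (key-step precursor)
13 | benzyl 5-{[2-(benzyloxycarbonyl)-3-heptyl-5-methoxyphenyl]oxy}-1-(tert-butyldimethylsilyloxy)-3-heptyl-7-oxabicyclo[2.2.1]hepta-2,5-diene-2-carboxylate (racemic) | CCCCCCCc1cc(OC)cc(OC2=CC3(O[Si](C)(C)C(C)(C)C)OC2C(CCCCCCC)=C3C(=O)OCc2ccccc2)c1C(=O)OCc1ccccc1 | intermediate (not isolated)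
14 | benzyl 2-[4-(benzyloxycarbonyl)-5-(tert-butyldimethylsilyloxy)-3-heptyl-2-hydroxyphenoxy]-6-heptyl-4-methoxybenzoate | CCCCCCCc1cc(OC)cc(Oc2cc(O[Si](C)(C)C(C)(C)C)c(C(=O)OCc3ccccc3)c(CCCCCCC)c2O)c1C(=O)OCc1ccccc1 | intermediate (key-step product)
15 | benzyl 2-[4-(benzyloxycarbonyl)-5-(tert-butyldimethylsilyloxy)-3-heptyl-2-methoxyphenoxy]-6-heptyl-4-methoxybenzoate | CCCCCCCc1cc(OC)cc(Oc2cc(O[Si](C)(C)C(C)(C)C)c(C(=O)OCc3ccccc3)c(CCCCCCC)c2OC)c1C(=O)OCc1ccccc1 | intermediate
16 | benzyl 2-[4-(benzyloxycarbonyl)-3-heptyl-5-hydroxy-2-methoxyphenoxy]-6-heptyl-4-methoxybenzoate | CCCCCCCc1cc(OC)cc(Oc2cc(O)c(C(=O)OCc3ccccc3)c(CCCCCCC)c2OC)c1C(=O)OCc1ccccc1 | intermediate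
17 | 2-(4-carboxy-3-heptyl-5-hydroxy-2-methoxyphenoxy)-6-heptyl-4-methoxybenzoic acid | CCCCCCCc1cc(OC)cc(Oc2cc(O)c(C(=O)O)c(CCCCCCC)c2OC)c1C(=O)O | target

**Step count and risk**

Total step count: 11. Longest linear sequence: 10 (steps 1–6 and 8–11); step 7 is a one-step side branch.

Steps most likely to fail:

1. Step 8. The β-alkyl ynoate is only a moderate dienophile. At the temperature needed, the cycloaddition may be outrun by decomposition of the silyloxyfuran (for example proton transfer from the phenolic product returning it to butenolide 8) or diverted into open-chain vinylogous Michael adducts that do not close ring B. The fallback keeps the ring construction but changes the acceptor to an aldehyde and defers the carboxyl oxidation level. It sets out from 9 (with the dienophile made from 11) and returns to the route at 17. Lithium nonynide 11 is quenched with DMF and then aqueous KH2PO4 to give dec-2-ynal F1, a much stronger dienophile than 12. Aldehyde F1 should add to 9 in CH2Cl2 at 0 °C to rt with the same regiochemistry and bridge opening, to give benzyl 2-[5-(tert-butyldimethylsilyloxy)-4-formyl-3-heptyl-2-hydroxyphenoxy]-6-heptyl-4-methoxybenzoate F2, in which ring B carries a formyl group at C1'. Methylation of F2 with MeI/K2CO3 in acetone gives benzyl 2-[5-(tert-butyldimethylsilyloxy)-4-formyl-3-heptyl-2-methoxyphenoxy]-6-heptyl-4-methoxybenzoate F3, the C5' methyl ether. Pinnick oxidation of F3 gives 4-{[2-(benzyloxycarbonyl)-3-heptyl-5-methoxyphenyl]oxy}-6-(tert-butyldimethylsilyloxy)-2-heptyl-3-methoxybenzoic acid F4, the ring B acid. TBAF/AcOH converts F4 into 4-{[2-(benzyloxycarbonyl)-3-heptyl-5-methoxyphenyl]oxy}-2-heptyl-6-hydroxy-3-methoxybenzoic acid F5, and hydrogenolysis of F5 over Pd/C gives 17.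

2. Step 5. The phenol is hydrogen-bonded to its ortho ester and attacks slowly, so base-induced γ-deprotonation and oligomerisation of the bromobutenolide may consume the electrophile first. The fallback forms the C–O bond before the lactone; it sets out from 6 and returns at 8. DABCO-catalysed oxa-Michael addition of 6 to methyl 4-hydroxybut-2-ynoate (COC(=O)C#CCO) in MeCN should give methyl (E)-3-{[2-(benzyloxycarbonyl)-3-heptyl-5-methoxyphenyl]oxy}-4-hydroxybut-2-enoate F6, the open-chain β-aryloxy enoate. In F6 the hydroxymethyl group is cis to the ester, so warming with catalytic PPTS in toluene should lactonise it, with loss of methanol, to butenolide 8.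

3. Step 9. Under carbonate the phenoxide may attack silicon, so that the silyl group is lost or moves between phenol oxygens; a mixture of unmethylated and wrongly methylated material would result. The fallback drops the protecting group and relies on chelation for selectivity; it sets out from 14 and returns at 16. TBAF/AcOH in THF under argon gives benzyl 2-[4-(benzyloxycarbonyl)-3-heptyl-2,5-dihydroxyphenoxy]-6-heptyl-4-methoxybenzoate F7, the free hydroquinone. One equivalent of MeI with K2CO3 in degassed acetone should then methylate F7 only at the C5' hydroxyl, because the C2' hydroxyl is hydrogen-bonded to the ester, giving 16.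

**Further compounds**

F1 | step 8 | dec-2-ynal | CCCCCCCC#CC=O
F2 | step 8 | benzyl 2-[5-(tert-butyldimethylsilyloxy)-4-formyl-3-heptyl-2-hydroxyphenoxy]-6-heptyl-4-methoxybenzoate | CCCCCCCc1cc(OC)cc(Oc2cc(O[Si](C)(C)C(C)(C)C)c(C=O)c(CCCCCCC)c2O)c1C(=O)OCc1ccccc1
F3 | step 8 | benzyl 2-[5-(tert-butyldimethylsilyloxy)-4-formyl-3-heptyl-2-methoxyphenoxy]-6-heptyl-4-methoxybenzoate | CCCCCCCc1cc(OC)cc(Oc2cc(O[Si](C)(C)C(C)(C)C)c(C=O)c(CCCCCCC)c2OC)c1C(=O)OCc1ccccc1
F4 | step 8 | 4-{[2-(benzyloxycarbonyl)-3-heptyl-5-methoxyphenyl]oxy}-6-(tert-butyldimethylsilyloxy)-2-heptyl-3-methoxybenzoic acid | CCCCCCCc1cc(OC)cc(Oc2cc(O[Si](C)(C)C(C)(C)C)c(C(=O)O)c(CCCCCCC)c2OC)c1C(=O)OCc1ccccc1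
F5 | step 8 | 4-{[2-(benzyloxycarbonyl)-3-heptyl-5-methoxyphenyl]oxy}-2-heptyl-6-hydroxy-3-methoxybenzoic acid | CCCCCCCc1cc(OC)cc(Oc2cc(O)c(C(=O)O)c(CCCCCCC)c2OC)c1C(=O)OCc1ccccc1
F6 | step 5 | methyl (E)-3-{[2-(benzyloxycarbonyl)-3-heptyl-5-methoxyphenyl]oxy}-4-hydroxybut-2-enoate | COC(=O)/C=C(\CO)Oc1cc(OC)cc(CCCCCCC)c1C(=O)OCc1ccccc1
F7 | step 9 | benzyl 2-[4-(benzyloxycarbonyl)-3-heptyl-2,5-dihydroxyphenoxy]-6-heptyl-4-methoxybenzoate | CCCCCCCc1cc(OC)cc(Oc2cc(O)c(C(=O)OCc3ccccc3)c(CCCCCCC)c2O)c1C(=O)OCc1ccccc1
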